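The second nucleophile is in solution from the start, but the first nucleophile has to leave its solid. So the epsilon run at 2.50 h reads 0% target against 2.1% other capture product.

- epsilon: starting material 0.41 M; second nucleophile 0.61 M; protic impurity 0.041 M; solid first nucleophile 0.451 M; run made earlier
- flask: starting material 0.41 M; second nucleophile 0.410 M; protic impurity 0.0410 M; solid first nucleophile 0.451 M; time 15 d

epsilon run (percent of the starting material charged)

| time / h | target / % | other capture product / % |
|---|---|---|
| 2.50 | 0 | 2.1 |
| 8.00 | 0.8 | 6.9 |
| 12.0 | 1.3 | 8.8 |
| 20.0 | 0.8 | 13.0 |
| 30.0 | 3.5 | 19.2 |
| 40.0 | 4.7 | 24.3 |

(scatter of a reading: 0.5 percentage points)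

- given per volume of solution although it is solid: solid first nucleophile
- steps thought possible: starting material <-> intermediate; first nucleophile + intermediate -> target; second nucleophile + intermediate -> other capture product; starting material + protic impurity -> quenched substrate; solid first nucleophile <-> first nucleophile
- at the start none of the solid first nucleophile is in solution

- ratio of target to other capture product at 3.0 h
- ratio of target to other capture product at 30 h
- ratio of target to other capture product at 15 d

Both nucleophiles take the intermediate, so the instantaneous ratio of target to other capture product (the selectivity) follows [first nucleophile]/[second nucleophile]. This reckoning lets [first nucleophile] climb in proportion to time. The epsilon readings at 30.0 h and 40.0 h, pooled, give a ratio of 0.189 at a mean 35.0 h. That makes 0.00329 M/h for the cumulative ratio multiplied by [second nucleophile] and divided by time, the climb constant.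

Two times then enter this reckoning for the flask. The climb time, in which the cumulative ratio reaches one, is 125 h. The use time of a pseudo-first-order loss of starting material comes from 6.9% other capture product in 8.00 h in the epsilon run. Rescaled to the flask's [second nucleophile], it is 172 h. The flask's 15 d exceeds it, so the late ratio tends to twice the use time over the climb time. That figure takes the climb as straight up to the end, so this reckoning holds it as an upper estimate.

| time | this reckoning | forecast |
|---|---|---|
| 3.0 h | 0.0240 | 0.09 |
| 30 h | 0.240 | 0.27 |
| 15 d | below 2.75 | 0.41 |

The forecast differs in its picture: “the solid dissolves quickly to a saturation level”.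

The flask gives 0.0313, 0.241 and 0.825.

    starting material ⇌ intermediate (K = 0.0450, k = 0.00330 /min)
    first nucleophile + intermediate → target (k = 0.00870 /M/min)
    second nucleophile + intermediate → other capture product (k = 0.00580 /M/min)
    starting material + protic impurity → quenched substrate (k = 0.00560 /M/min)
    solid first nucleophile ⇌ first nucleophile, rate k5*(cs5 - [first nucleophile]) while solid is left; crystals form when [first nucleophile] > cs5 (solubility = 0.270 M, k = 3.40 × 10⁻⁴ /min)

In the flask, [first nucleophile] stood at 0.126 M after 1.50 d and at 0.262 M after 15.0 d. The climb constant 0.00329 M/h gives 0.240 at 30 h in the flask, beside the 0.241 found. The neighbour charged with 0.25 M of second nucleophile has a climb time of 76.1 h, which gives 0.394 at 30 h, and that neighbour gave 0.400.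

The earlier runs and the new flask stem from a simulated flask on assumed constants; the scatter is artificial.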